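**Strategy.** Ring A is disconnected at C1–C2 (abietane numbering). The feature exploited is the δ-lactone C19(=O)–O–C20 that bridges C4 and C10 across C5. With this ring in place, a vinyl group on C10 (C1) and an allyl group on C4 (C3–C2) are held syn and 1,3-diaxial. One ring-closing metathesis then closes ring A, completes the 2-oxabicyclo[3.3.1]nonane and can only give the trans A/B fusion. The metathesis precursor is a cis-fused lactone on a dihydronaphthalene (rings B and C), made by a tethered Michael addition, whose C6=C7 bond is masked as an enol triflate. The hydroxyquinone of ring C is unveiled at the end.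

Key step: step 11

Remark: atoms are labelled by abietane numbering throughout (C18 = methyl on C4, C19 = lactone carbonyl on C4, C20 = lactone CH2 on C10); aldehyde 1 is taken as commercially available.

Step 1
Reactants: 1 4-isopropyl-3,5-dimethoxybenzaldehyde; 2 tert-butyl acrylate
Product: 3 tert-butyl 4-(4-isopropyl-3,5-dimethoxyphenyl)-4-oxobutanoate
Conditions: 3-benzyl-5-(2-hydroxyethyl)-4-methylthiazolium chloride (cat.), Et3N, EtOH, 75 °C
Reagents that add atoms: none
Why: Stetter reaction: the thiazolium carbene turns the aldehyde into an acyl anion equivalent that adds 1,4 to the acrylate, laying down C10 (here still the ketone carbon) and the C5–C6–C7 chain in one step.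

Step 2
Reactants: 3 tert-butyl 4-(4-isopropyl-3,5-dimethoxyphenyl)-4-oxobutanoate
Product: 5 tert-butyl 4-(4-isopropyl-3,5-dimethoxyphenyl)-5-oxopentanoate (racemic), via methyl enol ether 4 (not isolated)
Conditions: Ph3P(CH2OMe)Cl, KOtBu, THF, 0 °C to rt; then 1 M HCl, THF/H2O, rt
Reagents that add atoms: (methoxymethyl)triphenylphosphonium chloride COC[P+](c1ccccc1)(c1ccccc1)c1ccccc1.[Cl-]; water O
Why: Wittig one-carbon homologation: the methoxymethylene ylide converts the aryl ketone into enol ether 4, and mild acid hydrolysis should unveil the α-aryl aldehyde while the tert-butyl ester survives.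

Step 3
Reactants: 5 tert-butyl 4-(4-isopropyl-3,5-dimethoxyphenyl)-5-oxopentanoate
Product: 7 tert-butyl 5-hydroxy-4-(hydroxymethyl)-4-(4-isopropyl-3,5-dimethoxyphenyl)pentanoate, via hydroxy aldehyde 6 (not isolated)
Conditions: CH2O (37% aq.), K2CO3, THF/H2O, rt; then NaBH4, 0 °C
Reagents that add atoms: formaldehyde C=O
Why: Crossed aldol reaction of the enolisable α-aryl aldehyde with formaldehyde builds the quaternary carbon C10, and reduction of aldehyde 6 in the same flask should give the prochiral 1,3-diol, in which C10 is not yet a stereocenter.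

Step 4
Reactants: 7 tert-butyl 5-hydroxy-4-(hydroxymethyl)-4-(4-isopropyl-3,5-dimethoxyphenyl)pentanoate
Product: 8 tert-butyl (4R)-4-(hydroxymethyl)-4-(4-isopropyl-3,5-dimethoxyphenyl)-5-(propanoyloxy)pentanoate
Conditions: Burkholderia cepacia lipase, vinyl propanoate, t-BuOMe, 25 °C
Reagents that add atoms: vinyl propanoate CCC(=O)OC=C
Why: Lipase-catalysed desymmetrisation of a 2,2-disubstituted propane-1,3-diol by irreversible transesterification sets C10 through enantiotopic group selection by the enzyme (chosen by screening for the R monoester) and installs the propanoate that later serves as the tethered Michael donor.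

Step 5
Reactants: 8 tert-butyl (4R)-4-(hydroxymethyl)-4-(4-isopropyl-3,5-dimethoxyphenyl)-5-(propanoyloxy)pentanoate
Product: 9 tert-butyl (4S)-4-formyl-4-(4-isopropyl-3,5-dimethoxyphenyl)-5-(propanoyloxy)pentanoate
Conditions: Dess–Martin periodinane, CH2Cl2, 0 °C to rt
Reagents that add atoms: none
Why: Dess–Martin oxidation of the neopentylic primary alcohol proceeds without base, so the propanoate should not migrate, and C10 has no α-hydrogen and cannot epimerise.

Step 6
Reactants: 9 tert-butyl (4S)-4-formyl-4-(4-isopropyl-3,5-dimethoxyphenyl)-5-(propanoyloxy)pentanoate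
Product: 10 tert-butyl (4S)-4-(4-isopropyl-3,5-dimethoxyphenyl)-4-[(propanoyloxy)methyl]hex-5-enoate
Conditions: Ph3PCH3Br, KOtBu, THF, 0 °C
Reagents that add atoms: methyltriphenylphosphonium bromide C[P+](c1ccccc1)(c1ccccc1)c1ccccc1.[Br-]
Why: Wittig methylenation of the non-enolisable aldehyde should give the C10 vinyl group (C1) needed for the metathesis.

Step 7
Reactants: 10 tert-butyl (4S)-4-(4-isopropyl-3,5-dimethoxyphenyl)-4-[(propanoyloxy)methyl]hex-5-enoate
Product: 12 [(1S)-1-ethenyl-6-isopropyl-5,7-dimethoxy-4-oxo-1,2,3,4-tetrahydronaphthalen-1-yl]methyl propanoate, via carboxylic acid 11 (not isolated)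
Conditions: CF3COOH, CH2Cl2, 0 °C to rt; then (CF3CO)2O, 0 °C
Reagents that add atoms: none
Why: Acidolysis of the tert-butyl ester and intramolecular Friedel–Crafts acylation through the mixed trifluoroacetic anhydride close ring B at C8, which is ortho and para to the two methoxy groups, and the two ortho positions of the symmetric arene are equivalent so no regioisomer can form.

Step 8
Reactants: 12 [(1S)-1-ethenyl-6-isopropyl-5,7-dimethoxy-4-oxo-1,2,3,4-tetrahydronaphthalen-1-yl]methyl propanoate
Product: 14 [(1R)-1-ethenyl-6-isopropyl-5,7-dimethoxy-4-oxo-1,4-dihydronaphthalen-1-yl]methyl propanoate, via silyl enol ether 13 (not isolated)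
Conditions: Me3SiOTf, Et3N, CH2Cl2, 0 °C; then Pd(OAc)2 (1 equiv), MeCN, rt
Reagents that add atoms: none
Why: Saegusa–Ito dehydrogenation: the silyl enol ether formed at C6, the only enolisable ketone position, is palladated and loses the C5 hydrogen by β-hydride elimination, and the enone cannot tautomerise to a naphthol because C10 is quaternary (the descriptor changes only through priorities).

Step 9
Reactants: 14 [(1R)-1-ethenyl-6-isopropyl-5,7-dimethoxy-4-oxo-1,4-dihydronaphthalen-1-yl]methyl propanoate
Product: 16 cis-fused δ-lactone enol triflate (5S,10R; C4 epimers), via lithium ketone enolate 15 (not isolated)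
Conditions: LiN(SiMe3)2, THF, −78 °C; then PhNTf2, −78 °C to rt
Reagents that add atoms: N-phenylbis(trifluoromethanesulfonimide) O=S(=O)(N(c1ccccc1)S(=O)(=O)C(F)(F)F)C(F)(F)F
Why: Intramolecular 6-exo Michael addition of the propanoate enolate to the non-enolisable enone forms the C4–C5 bond and the lactone; the C20–O tether reaches C5 only from its own face, so the lactone is cis-fused and C5 is set by C10 (C4 is uncontrolled and need not be), and O-triflation of the resulting ketone enolate masks C6=C7 in its final position.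

Step 10
Reactants: 16 cis-fused δ-lactone enol triflate (5S,10R; C4 epimers)
Product: 18 C4-allylated lactone enol triflate (4S,5R,10R), via lithium lactone enolate 17 (not isolated)
Conditions: LiN(iPr)2, THF, −78 °C; then allyl bromide, −78 to −30 °C
Reagents that add atoms: allyl bromide C=CCBr
Why: Alkylation of the lactone enolate creates the C4 quaternary center, and the electrophile should enter anti to the adjacent C5–C6 bond on the convex face of the cis-fused bicycle, which places the allyl group syn to the C10 vinyl group and the methyl group on the ring B side.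

Step 11
Reactants: 18 C4-allylated lactone enol triflate (4S,5R,10R)
Product: 19 (4S,5R,10R)-12,14-dimethoxy-7-(trifluoromethanesulfonyloxy)abieta-1,6,8,11,13-pentaen-19,20-olide
Conditions: second-generation Grubbs catalyst (5 mol %), CH2Cl2 (0.005 M), 40 °C
Reagents that add atoms: none
Why: Ring-closing olefin metathesis by the metallacyclobutane mechanism: the ruthenium alkylidene loads onto the unhindered allyl terminus (C2), engages the C10 vinyl group in a [2+2] cycloaddition and cycloreversion, and releases ethene. The closest known reaction type is the metathesis of cis-1,3-diaxial alkenyl groups on a six-membered ring to a bicyclo[3.3.1]nonene. Ring A closes as a six-membered cyclohexene through the new C1=C2 bond, which at the same time makes the lactone ring part of a 2-oxabicyclo[3.3.1]nonane. No stereocenter is formed; the trans A/B fusion follows from C4, C5 and C10, since the lactone lets only the syn pair of alkenyl groups meet. The step needs chemoselectivity for the two terminal alkenes over the C6=C7 bond and ring closure in preference to oligomerisation: the enol triflate alkene is trisubstituted, electron-poor and endocyclic, and the lactone chair that avoids a 1,3-diaxial aryl/methyl clash places vinyl and allyl diaxial and within reach, helped by high dilution.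

Step 12
Reactants: 19 (4S,5R,10R)-12,14-dimethoxy-7-(trifluoromethanesulfonyloxy)abieta-1,6,8,11,13-pentaen-19,20-olide
Product: 20 (4S,5R,10R)-12,14-dimethoxy-7-(trifluoromethanesulfonyloxy)abieta-6,8,11,13-tetraen-19,20-olide
Conditions: 2-nitrobenzenesulfonyl hydrazide, Et3N, CH2Cl2, rt
Reagents that add atoms: none
Why: Diimide reduction: concerted syn transfer of two hydrogens should saturate the unhindered cis-disubstituted C1=C2 bond much faster than the trisubstituted, electron-poor enol triflate alkene, and it leaves triflate and lactone untouched.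

Step 13
Reactants: 20 (4S,5R,10R)-12,14-dimethoxy-7-(trifluoromethanesulfonyloxy)abieta-6,8,11,13-tetraen-19,20-olide
Product: 21 (4S,5R,10R)-12,14-dimethoxyabieta-6,8,11,13-tetraen-19,20-olide
Conditions: Pd(OAc)2 (cat.), PPh3, HCOOH, n-Bu3N, DMF, 60 °C
Reagents that add atoms: none
Why: Palladium-catalysed formate reduction of the enol triflate (oxidative addition to zerovalent palladium, formate exchange, loss of CO2, reductive elimination) should replace the triflate by hydrogen and leave C6=C7 in place.

Step 14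
Reactants: 21 (4S,5R,10R)-12,14-dimethoxyabieta-6,8,11,13-tetraen-19,20-olide
Product: 22 (4S,5R,10R)-12,14-dihydroxyabieta-6,8,11,13-tetraen-19,20-olide
Conditions: BBr3, CH2Cl2, −78 to 0 °C
Reagents that add atoms: none
Why: Lewis-acid cleavage of both aryl methyl ethers, a reaction that tolerates styrene-type alkenes on this isopropyl-dimethoxyarene pattern, should leave the bridged lactone intact at low temperature.

Step 15
Reactants: 22 (4S,5R,10R)-12,14-dihydroxyabieta-6,8,11,13-tetraen-19,20-olide
Product: 23 (4S,5R,10R)-12-hydroxy-11,14-dioxoabieta-6,8,12-trien-19,20-olide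
Conditions: (KSO3)2NO, KH2PO4, acetone/H2O, rt
Reagents that add atoms: potassium nitrosodisulfonate [K+].[K+].[O]N(S(=O)(=O)[O-])S(=O)(=O)[O-]
Why: Teuber oxidation: the nitroxyl radical oxidises the C14 phenol through its free para position C11 to the para-quinone, and the C12 hydroxyl remains as the hydroxyquinone.

Step 16
Reactants: 23 (4S,5R,10R)-12-hydroxy-11,14-dioxoabieta-6,8,12-trien-19,20-olide
Product: 24 (4S,5R,10R)-12-acetoxy-11,14-dioxoabieta-6,8,12-trien-19,20-olide
Conditions: Ac2O, pyridine, 0 °C to rt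
Reagents that add atoms: acetic anhydride CC(=O)OC(C)=O
Why: O-Acylation of the acidic hydroxyquinone hydroxyl with acetic anhydride under pyridine catalysis should give the acetate without touching the lactone.

**Compound list**

1 | 4-isopropyl-3,5-dimethoxybenzaldehyde | COc1cc(C=O)cc(OC)c1C(C)C | starting material
2 | tert-butyl acrylate | C=CC(=O)OC(C)(C)C | starting material
3 | tert-butyl 4-(4-isopropyl-3,5-dimethoxyphenyl)-4-oxobutanoate | COc1cc(cc(OC)c1C(C)C)C(=O)CCC(=O)OC(C)(C)C | intermediate
4 | tert-butyl 4-(4-isopropyl-3,5-dimethoxyphenyl)-5-methoxypent-4-enoate (E/Z mixture) | COC=C(CCC(=O)OC(C)(C)C)c1cc(OC)c(C(C)C)c(OC)c1 | intermediate (not isolated)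
5 | tert-butyl 4-(4-isopropyl-3,5-dimethoxyphenyl)-5-oxopentanoate (racemic) | COc1cc(cc(OC)c1C(C)C)C(C=O)CCC(=O)OC(C)(C)C | intermediate
6 | tert-butyl 4-formyl-5-hydroxy-4-(4-isopropyl-3,5-dimethoxyphenyl)pentanoate (racemic) | COc1cc(cc(OC)c1C(C)C)C(CO)(C=O)CCC(=O)OC(C)(C)C | intermediate (not isolated)
7 | tert-butyl 5-hydroxy-4-(hydroxymethyl)-4-(4-isopropyl-3,5-dimethoxyphenyl)pentanoate (prochiral diol) | COc1cc(cc(OC)c1C(C)C)C(CO)(CO)CCC(=O)OC(C)(C)C | intermediate
8 | tert-butyl (4R)-4-(hydroxymethyl)-4-(4-isopropyl-3,5-dimethoxyphenyl)-5-(propanoyloxy)pentanoate | COc1cc(cc(OC)c1C(C)C)[C@](COC(=O)CC)(CCC(=O)OC(C)(C)C)CO | intermediate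
9 | tert-butyl (4S)-4-formyl-4-(4-isopropyl-3,5-dimethoxyphenyl)-5-(propanoyloxy)pentanoate | COc1cc(cc(OC)c1C(C)C)[C@](COC(=O)CC)(CCC(=O)OC(C)(C)C)C=O | intermediate
10 | tert-butyl (4S)-4-(4-isopropyl-3,5-dimethoxyphenyl)-4-[(propanoyloxy)methyl]hex-5-enoate | COc1cc(cc(OC)c1C(C)C)[C@](COC(=O)CC)(CCC(=O)OC(C)(C)C)C=C | intermediate
11 | (4S)-4-(4-isopropyl-3,5-dimethoxyphenyl)-4-[(propanoyloxy)methyl]hex-5-enoic acid | COc1cc(cc(OC)c1C(C)C)[C@](COC(=O)CC)(CCC(=O)O)C=C | intermediate (not isolated)
12 | [(1S)-1-ethenyl-6-isopropyl-5,7-dimethoxy-4-oxo-1,2,3,4-tetrahydronaphthalen-1-yl]methyl propanoate | O=C1CC[C@](COC(=O)CC)(C=C)c2cc(OC)c(C(C)C)c(OC)c12 | intermediate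
13 | [(1S)-1-ethenyl-6-isopropyl-5,7-dimethoxy-4-(trimethylsilyloxy)-1,2-dihydronaphthalen-1-yl]methyl propanoate | C[Si](C)(C)OC1=CC[C@](COC(=O)CC)(C=C)c2cc(OC)c(C(C)C)c(OC)c12 | intermediate (not isolated)
14 | [(1R)-1-ethenyl-6-isopropyl-5,7-dimethoxy-4-oxo-1,4-dihydronaphthalen-1-yl]methyl propanoate | O=C1C=C[C@](COC(=O)CC)(C=C)c2cc(OC)c(C(C)C)c(OC)c12 | intermediate
15 | lithium enolate (C7–OLi, C6=C7) of the cis-fused keto lactone formed by the Michael addition; 5S,10R; C4 epimers | CC1C(=O)OC[C@@]2(C=C)c3cc(OC)c(C(C)C)c(OC)c3C(O[Li])=C[C@@H]12 | intermediate (not isolated)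
16 | cis-fused tricycle: δ-lactone O–C20H2–C10–C5–C4H(CH3)–C19(=O) fused at C5–C10 to the 1,2-dihydronaphthalene (C6=C7–OTf, 12,14-dimethoxy, 13-isopropyl), vinyl on C10; 5S,10R; both C4 epimers | CC1C(=O)OC[C@@]2(C=C)c3cc(OC)c(C(C)C)c(OC)c3C(OS(=O)(=O)C(F)(F)F)=C[C@@H]12 | intermediate
17 | lithium enolate (C4=C19–OLi) of lactone 16; 5R,10R | CC1=C(O[Li])OC[C@@]2(C=C)c3cc(OC)c(C(C)C)c(OC)c3C(OS(=O)(=O)C(F)(F)F)=C[C@@H]12 | intermediate (not isolated)
18 | lactone 16 carrying methyl and allyl on C4, allyl syn to the C10 vinyl group; 4S,5R,10R | C=CC[C@]1(C)C(=O)OC[C@@]2(C=C)c3cc(OC)c(C(C)C)c(OC)c3C(OS(=O)(=O)C(F)(F)F)=C[C@@H]12 | intermediate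
19 | (4S,5R,10R)-12,14-dimethoxy-7-(trifluoromethanesulfonyloxy)abieta-1,6,8,11,13-pentaen-19,20-olide | COc1cc2c(c(OC)c1C(C)C)C(OS(=O)(=O)C(F)(F)F)=C[C@@H]3[C@]24C=CC[C@]3(C)C(=O)OC4 | intermediate
20 | (4S,5R,10R)-12,14-dimethoxy-7-(trifluoromethanesulfonyloxy)abieta-6,8,11,13-tetraen-19,20-olide | COc1cc2c(c(OC)c1C(C)C)C(OS(=O)(=O)C(F)(F)F)=C[C@@H]3[C@]24CCC[C@]3(C)C(=O)OC4 | intermediate
21 | (4S,5R,10R)-12,14-dimethoxyabieta-6,8,11,13-tetraen-19,20-olide | COc1cc2c(c(OC)c1C(C)C)C=C[C@@H]3[C@]24CCC[C@]3(C)C(=O)OC4 | intermediate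
22 | (4S,5R,10R)-12,14-dihydroxyabieta-6,8,11,13-tetraen-19,20-olide | Oc1cc2c(c(O)c1C(C)C)C=C[C@@H]3[C@]24CCC[C@]3(C)C(=O)OC4 | intermediate
23 | (4S,5R,10R)-12-hydroxy-11,14-dioxoabieta-6,8,12-trien-19,20-olide | OC1=C(C(C)C)C(=O)C2=C(C1=O)[C@]13CCC[C@](C)(C(=O)OC1)[C@@H]3C=C2 | intermediate
24 | (4S,5R,10R)-12-acetoxy-11,14-dioxoabieta-6,8,12-trien-19,20-olide | CC(=O)OC1=C(C(C)C)C(=O)C2=C(C1=O)[C@]13CCC[C@](C)(C(=O)OC1)[C@@H]3C=C2 | target

Total step count: 16. Longest linear sequence: 16 steps (1 to 24).

**Steps most likely to fail**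

Risk 1 (step 4): the lipase may discriminate the two enantiotopic hydroxymethyl groups of 7 poorly, and 1,3-acyl migration in the monoester may erode the enantiomeric purity further. The fallback sets out from 3 and returns at 10, with reagent-controlled stereochemistry. Horner–Wadsworth–Emmons reaction of ketone 3 (triethyl phosphonoacetate, NaH, THF) should give, after removal of the minor Z isomer, the E-configured unsaturated diester F1. iBu2AlH (CH2Cl2, −78 °C) should reduce only the conjugated ethyl ester to the allylic alcohol F2. Sharpless epoxidation (Ti(OiPr)4, L-(+)-diethyl tartrate, t-BuOOH, 4 Å sieves, CH2Cl2, −20 °C) should give the (2S,3S)-epoxy alcohol F3, which is silylated (t-BuMe2SiCl, imidazole) to the epoxy silyl ether F4. The bulky Lewis acid MeAl(OC6H2-4-Br-2,6-tBu2)2 (CH2Cl2, −78 °C) should open the epoxide at the benzylic carbon and shift the siloxymethyl group to it with inversion, giving the quaternary β-siloxy aldehyde F5. Wittig methylenation then gives the vinyl silyl ether F6, n-Bu4NF the primary alcohol F7, and propanoic anhydride/DMAP returns to 10.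

Risk 2 (step 9): the propanoate enolate may fail to close the lactone (the ester prefers the rotamer that keeps the enolate away from C5, and intermolecular Claisen condensation or amide conjugate addition can compete), or O-triflation of the hindered enolate may be incomplete. The fallback sets out from 14 and returns at 16, replacing the anionic closure by a radical one (Ueno–Stork cyclisation). Methanolysis of 14 (K2CO3, MeOH) gives the hydroxymethyl enone F8. N-Bromosuccinimide and ethyl 1-propenyl ether (CH2Cl2, −20 °C) give the mixed bromoacetal F9. n-Bu3SnH/AIBN (benzene, 80 °C) generates a nucleophilic secondary radical that should add 6-exo to C5 of the enone from the tether face, giving the cis-fused cyclic acetal ketone F10. CrO3/H2SO4 in acetone oxidises the acetal to the keto lactone F11, and LiN(SiMe3)2 followed by PhNTf2 enolises the ketone at C6 and gives 16.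

Risk 3 (step 10): facial selectivity of the alkylation may be poor or reversed (allyl entering syn to ring B), and the resulting C4 epimer cannot undergo the metathesis. The fallback sets out from 14 and returns at 18, reversing the order in which the two C4 substituents arrive. The hydroxymethyl enone F8 (from 14 by methanolysis as above) is acylated with pent-4-enoyl chloride (pyridine, CH2Cl2) to the pent-4-enoate F12. LiN(SiMe3)2 followed by PhNTf2 gives, by the same Michael addition and triflation, the lactone enol triflate F13 that carries the allyl group and a hydrogen at C4. Deprotonation (LiN(iPr)2) and methylation (CH3I) then place the methyl group on the face the electrophile prefers, which gives 18 if that face is the one syn to ring B.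

**Further compounds**

F1 | step 4 | 6-tert-butyl 1-ethyl (2E)-3-(4-isopropyl-3,5-dimethoxyphenyl)hex-2-enedioate | CCOC(=O)/C=C(\CCC(=O)OC(C)(C)C)c1cc(OC)c(C(C)C)c(OC)c1
F2 | step 4 | tert-butyl (4E)-6-hydroxy-4-(4-isopropyl-3,5-dimethoxyphenyl)hex-4-enoate | OC/C=C(\CCC(=O)OC(C)(C)C)c1cc(OC)c(C(C)C)c(OC)c1
F3 | step 4 | tert-butyl 3-[(2S,3S)-3-(hydroxymethyl)-2-(4-isopropyl-3,5-dimethoxyphenyl)oxiran-2-yl]propanoate | OC[C@@H]1O[C@@]1(CCC(=O)OC(C)(C)C)c1cc(OC)c(C(C)C)c(OC)c1
F4 | step 4 | tert-butyl 3-[(2S,3S)-3-[(tert-butyldimethylsilyloxy)methyl]-2-(4-isopropyl-3,5-dimethoxyphenyl)oxiran-2-yl]propanoate | CC(C)(C)[Si](C)(C)OC[C@@H]1O[C@@]1(CCC(=O)OC(C)(C)C)c1cc(OC)c(C(C)C)c(OC)c1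
F5 | step 4 | tert-butyl (4S)-5-(tert-butyldimethylsilyloxy)-4-formyl-4-(4-isopropyl-3,5-dimethoxyphenyl)pentanoate | COc1cc(cc(OC)c1C(C)C)[C@](CO[Si](C)(C)C(C)(C)C)(CCC(=O)OC(C)(C)C)C=O
F6 | step 4 | tert-butyl (4S)-4-[(tert-butyldimethylsilyloxy)methyl]-4-(4-isopropyl-3,5-dimethoxyphenyl)hex-5-enoate | COc1cc(cc(OC)c1C(C)C)[C@](CO[Si](C)(C)C(C)(C)C)(CCC(=O)OC(C)(C)C)C=C
F7 | step 4 | tert-butyl (4S)-4-(hydroxymethyl)-4-(4-isopropyl-3,5-dimethoxyphenyl)hex-5-enoate | COc1cc(cc(OC)c1C(C)C)[C@](CO)(CCC(=O)OC(C)(C)C)C=C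
F8 | step 9 | (4R)-4-ethenyl-4-(hydroxymethyl)-7-isopropyl-6,8-dimethoxynaphthalen-1(4H)-one | O=C1C=C[C@](CO)(C=C)c2cc(OC)c(C(C)C)c(OC)c12
F9 | step 9 | (4R)-4-[(2-bromo-1-ethoxypropoxy)methyl]-4-ethenyl-7-isopropyl-6,8-dimethoxynaphthalen-1(4H)-one (mixture at the two acetal-chain centers) | O=C1C=C[C@](COC(OCC)C(C)Br)(C=C)c2cc(OC)c(C(C)C)c(OC)c12
F10 | step 9 | cis-fused cyclic acetal ketone: 2-ethoxytetrahydropyran O–C20H2–C10–C5–C4H(CH3)–C19H(OEt) fused at C5–C10 to the 1-tetralone (C7=O, 12,14-dimethoxy, 13-isopropyl), vinyl on C10; 5S,10R; epimers at C4 and C19 | CC1C(OCC)OC[C@@]2(C=C)c3cc(OC)c(C(C)C)c(OC)c3C(=O)C[C@@H]12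
F11 | step 9 | cis-fused keto lactone, the C7 ketone corresponding to enol triflate 16; 5S,10R; C4 epimers | CC1C(=O)OC[C@@]2(C=C)c3cc(OC)c(C(C)C)c(OC)c3C(=O)C[C@@H]12
F12 | step 10 | [(1R)-1-ethenyl-6-isopropyl-5,7-dimethoxy-4-oxo-1,4-dihydronaphthalen-1-yl]methyl pent-4-enoate | O=C1C=C[C@](COC(=O)CCC=C)(C=C)c2cc(OC)c(C(C)C)c(OC)c12
F13 | step 10 | analogue of lactone enol triflate 16 with allyl in place of methyl on C4; 5S,10R; C4 epimers | C=CCC1C(=O)OC[C@@]2(C=C)c3cc(OC)c(C(C)C)c(OC)c3C(OS(=O)(=O)C(F)(F)F)=C[C@@H]12
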